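**Plan**
- Retrosynthesis: the two silyl ethers are removed, C2 is raised to the carboxyl level, and ring C is cut at C3–C4 and O1–C2.
- Enabling feature: O1 sits on C8a, ortho to C4a with its benzylic C4, and O7 is para to C4a, so ring A is a latent ortho-quinone methide (C4 electrophilic, O1 nucleophilic).
- C3 is benzylic to ring B and α to C2, so it is the α-carbon of a ring B arylacetic acid.
- Forward: the pyran of ring B is made first (propargyl ether Claisen cascade) and the aldehyde is homologated to an arylacetic 4-nitrophenyl ester; ring A becomes a prenylated ortho-hydroxybenzyl sulfone.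
- Ring C is closed last by an isothiourea-catalysed formal [4+2] annulation that joins the halves and sets C3 (3R) under catalyst control.
- The helpers leave afterwards: the C2 carbonyl by iBu2AlH then Et3SiH/BF3·OEt2 (the sulfinate is lost in the key step itself), the silyl groups by fluoride.

Key step: step 12

Assumption: the sense of induction of (R)-BTM is taken from the accepted model (Z-enolate, 1,5-O···S lock, attack anti to the catalyst phenyl group), which predicts the 3R lactone; if a model reaction shows the opposite sense, the equally available (S)-BTM is used.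

Step 1
Reactants: 1 2,4-dihydroxybenzaldehyde
Product: 2 2-hydroxy-4-[(triisopropylsilyl)oxy]benzaldehyde
Conditions: TIPSCl (1.05 equiv), imidazole, DMF, 0 °C
Reagents that add atoms: chlorotriisopropylsilane, CC(C)[Si](Cl)(C(C)C)C(C)C
Why: Regioselective O-silylation, in which the C2 hydroxyl is locked in a hydrogen bond to the formyl oxygen so that the bulky silyl chloride should take only the free, more acidic C4 hydroxyl.

Step 2
Reactants: 2 2-hydroxy-4-[(triisopropylsilyl)oxy]benzaldehyde
Product: 3 2-[(2-methylbut-3-yn-2-yl)oxy]-4-[(triisopropylsilyl)oxy]benzaldehyde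
Conditions: 3-chloro-3-methylbut-1-yne, DBU, CuCl2 (1 mol %), MeCN, 0 °C
Reagents that add atoms: 3-chloro-3-methylbut-1-yne, CC(C)(Cl)C#C
Why: Copper-catalysed O-propargylation of a phenoxide with a tertiary propargylic chloride should alkylate the one remaining hydroxyl under cold, anhydrous conditions that spare the aryl silyl ether.

Step 3
Reactants: 3 2-[(2-methylbut-3-yn-2-yl)oxy]-4-[(triisopropylsilyl)oxy]benzaldehyde
Product: 6 2,2-dimethyl-5-[(triisopropylsilyl)oxy]-2H-chromene-8-carbaldehyde, via allenylphenol 4 (not isolated), via dienone 5 (not isolated)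
Conditions: o-xylene, 140 °C
Reagents that add atoms: none
Why: Aryl propargyl ether Claisen cascade, in which the [3,3] shift can reach only C3 because the other ortho carbon carries the formyl group, and tautomerisation to 4, 1,5-hydrogen shift to 5 and oxa-6π electrocyclisation should close the dimethylpyran of ring B on the oxygen next to the future attachment carbon.

Step 4
Reactants: 6 2,2-dimethyl-5-[(triisopropylsilyl)oxy]-2H-chromene-8-carbaldehyde
Product: 7 8-(2-methoxyethenyl)-2,2-dimethyl-5-[(triisopropylsilyl)oxy]-2H-chromene (E/Z mixture)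
Conditions: Ph3P(CH2OMe)Cl, KOtBu, THF, 0 °C, then 6
Reagents that add atoms: (methoxymethyl)triphenylphosphonium chloride, COC[P+](c1ccccc1)(c1ccccc1)c1ccccc1.[Cl-]
Why: Wittig methoxymethylenation with the preformed non-stabilised ylide is the standard one-carbon homologation of an aryl aldehyde.

Step 5
Reactants: 7 8-(2-methoxyethenyl)-2,2-dimethyl-5-[(triisopropylsilyl)oxy]-2H-chromene
Product: 8 2-{2,2-dimethyl-5-[(triisopropylsilyl)oxy]-2H-chromen-8-yl}acetaldehyde
Conditions: 2 M aq. HCl, THF, rt; used crude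
Reagents that add atoms: water, O
Why: Acid-catalysed enol ether hydrolysis should unmask the arylacetaldehyde, while the aryl silyl ether and the chromene tolerate cold dilute acid.

Step 6
Reactants: 8 2-{2,2-dimethyl-5-[(triisopropylsilyl)oxy]-2H-chromen-8-yl}acetaldehyde
Product: 9 2-{2,2-dimethyl-5-[(triisopropylsilyl)oxy]-2H-chromen-8-yl}acetic acid
Conditions: NaClO2, NaH2PO4, 2-methyl-2-butene (excess), t-BuOH–H2O, 0 °C
Reagents that add atoms: sodium chlorite, [Na+].[O-]Cl=O
Why: Pinnick oxidation converts the aldehyde to the acid under buffered conditions, the excess 2-methyl-2-butene trapping HOCl before it can reach the chromene double bond.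

Step 7
Reactants: 9 2-{2,2-dimethyl-5-[(triisopropylsilyl)oxy]-2H-chromen-8-yl}acetic acid
Product: 10 4-nitrophenyl 2-{2,2-dimethyl-5-[(triisopropylsilyl)oxy]-2H-chromen-8-yl}acetate
Conditions: 4-nitrophenol, DCC, DMAP (5 mol %), CH2Cl2, 0 °C → rt
Reagents that add atoms: 4-nitrophenol, Oc1ccc(cc1)[N+](=O)[O-]
Why: Steglich esterification gives an aryl ester active enough to acylate an isothiourea, whose aryloxide later serves as the internal base.

Step 8
Reactants: 11 5-bromo-2,4-dihydroxybenzaldehyde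
Product: 12 5-bromo-2-hydroxy-4-[(triisopropylsilyl)oxy]benzaldehyde
Conditions: TIPSCl (1.05 equiv), imidazole, DMF, 0 °C → rt
Reagents that add atoms: chlorotriisopropylsilane, CC(C)[Si](Cl)(C(C)C)C(C)C
Why: Regioselective O-silylation as in step 1, the chelated C2 hydroxyl staying free to become O1 of the ortho-quinone methide.

Step 9
Reactants: 12 5-bromo-2-hydroxy-4-[(triisopropylsilyl)oxy]benzaldehyde
Product: 13 2-hydroxy-5-(3-methylbut-2-en-1-yl)-4-[(triisopropylsilyl)oxy]benzaldehyde
Conditions: tributyl(3-methylbut-2-en-1-yl)stannane, Pd(PPh3)4 (5 mol %), DMF, 90 °C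
Reagents that add atoms: tributyl(3-methylbut-2-en-1-yl)stannane, CCCC[Sn](CCCC)(CCCC)CC=C(C)C
Why: Migita–Kosugi–Stille coupling, in which zerovalent palladium inserts into the C–Br bond and reductive elimination from the less hindered primary terminus of the prenyl–palladium intermediate should give the linear prenyl arene under neutral conditions that leave phenol, aldehyde and silyl ether alone.

Step 10
Reactants: 13 2-hydroxy-5-(3-methylbut-2-en-1-yl)-4-[(triisopropylsilyl)oxy]benzaldehyde
Product: 14 2-(hydroxymethyl)-4-(3-methylbut-2-en-1-yl)-5-[(triisopropylsilyl)oxy]phenol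
Conditions: NaBH4, THF–EtOH, 0 °C
Reagents that add atoms: none
Why: Borohydride reduction of the salicylaldehyde gives the salicyl alcohol without touching the alkene or the silyl ether.

Step 11
Reactants: 14 2-(hydroxymethyl)-4-(3-methylbut-2-en-1-yl)-5-[(triisopropylsilyl)oxy]phenol
Product: 16 4-(3-methylbut-2-en-1-yl)-2-[(4-methylbenzenesulfonyl)methyl]-5-[(triisopropylsilyl)oxy]phenol, via benzylic cation 15 (not isolated)
Conditions: p-TolSO2H (1.5 equiv, freshly liberated from its sodium salt), CH2Cl2, rt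
Reagents that add atoms: 4-methylbenzenesulfinic acid, Cc1ccc(cc1)S(=O)O
Why: Acid-promoted SN1 substitution, in which the sulfinic acid protonates the benzylic hydroxyl, loss of water gives cation 15 (stabilised by the ortho hydroxyl and the para silyloxy group) and the soft sulfur of the sulfinate captures it, the known conversion of ortho-hydroxybenzyl alcohols into ortho-hydroxybenzyl sulfones, giving a bench-stable precursor from which base can later release the ortho-quinone methide.

Step 12
Reactants: 10 4-nitrophenyl 2-{2,2-dimethyl-5-[(triisopropylsilyl)oxy]-2H-chromen-8-yl}acetate; 16 4-(3-methylbut-2-en-1-yl)-2-[(4-methylbenzenesulfonyl)methyl]-5-[(triisopropylsilyl)oxy]phenol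
Product: 19 (3R)-3-{2,2-dimethyl-5-[(triisopropylsilyl)oxy]-2H-chromen-8-yl}-6-(3-methylbut-2-en-1-yl)-7-[(triisopropylsilyl)oxy]-3,4-dihydro-2H-chromen-2-one, via ortho-quinone methide 17 (not isolated), via ammonium enolate 18 (not isolated)
Conditions: (R)-BTM [(2R)-2-phenyl-2,3-dihydrobenzo[d]imidazo[2,1-b]thiazole] (10 mol %), iPr2NEt (2.2 equiv), 4 Å molecular sieves, CH2Cl2, 0 °C; cold dilute acid quench
Reagents that add atoms: none
Why: iPr2NEt deprotonates phenol 16, which expels sulfinate (1,4-elimination, assisted by the para silyloxy group) to release 17 slowly, while (R)-BTM is acylated by 10 and the 4-nitrophenoxide set free deprotonates the acyl ammonium ion to (Z)-ammonium enolate 18; the α-carbon of 18 (future C3) adds to the exocyclic methylene (future C4) of 17 with rearomatisation of ring A, and the ring A phenoxide (O1) then acylates on the acyl ammonium carbon (future C2), which closes ring C and returns the catalyst. The closest known reaction type is the Lewis-base-catalysed (isothiourea or N-heterocyclic carbene) Michael addition–lactonisation of C1-enolates of arylacetic acid derivatives with ortho-quinone methides generated in the flask, a formal [4+2] annulation giving 3,4-dihydrocoumarins. Ring C is closed in the mode 6-exo-trig (O1 onto the acyl carbon) directly after the intermolecular C3–C4 bond formation or, seen as one event, by an asynchronous hetero-Diels–Alder addition of the enolate double bond across the C4=C4a–C8a=O1 heterodiene. The only stereocentre, C3, is controlled by the catalyst: in 18 the enolate oxygen is held syn-coplanar to the catalyst sulfur (1,5-O···S contact), the phenyl group of (R)-BTM covers one face, and C4 is delivered to the open face, which by this model gives the 3R configuration. The step needs C-alkylation of the enolate to beat O-alkylation, self-condensation of 17 and addition of 17 to the prenyl and chromene alkenes, and needs the product not to epimerise; the first should be secured by the low stationary concentration of 17, the high nucleophilicity of the enolate carbon and the unhindered CH2 terminus (which raises no regiochemical or second stereochemical question), the second by the low kinetic acidity of the lactone α-hydrogen towards the hindered amine at 0 °C. Silylation of O7 leaves O1 as the only free phenol, so only the ortho-quinone methide, and no para-quinone methide, can form.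

Step 13
Reactants: 19 (3R)-3-{2,2-dimethyl-5-[(triisopropylsilyl)oxy]-2H-chromen-8-yl}-6-(3-methylbut-2-en-1-yl)-7-[(triisopropylsilyl)oxy]-3,4-dihydro-2H-chromen-2-one
Product: 20 (3R)-3-{2,2-dimethyl-5-[(triisopropylsilyl)oxy]-2H-chromen-8-yl}-6-(3-methylbut-2-en-1-yl)-7-[(triisopropylsilyl)oxy]-3,4-dihydro-2H-chromen-2-ol (mixture of C2 epimers)
Conditions: iBu2AlH (1.1 equiv), CH2Cl2, −78 °C; used crude at once
Reagents that add atoms: none
Why: Partial reduction of the lactone by iBu2AlH at −78 °C stops at the aluminium hemiacetal and gives the lactol on work-up, as is usual for 3,4-dihydrocoumarins, with no base present to epimerise C3.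

Step 14
Reactants: 20 (3R)-3-{2,2-dimethyl-5-[(triisopropylsilyl)oxy]-2H-chromen-8-yl}-6-(3-methylbut-2-en-1-yl)-7-[(triisopropylsilyl)oxy]-3,4-dihydro-2H-chromen-2-ol
Product: 22 (3R)-3-{2,2-dimethyl-5-[(triisopropylsilyl)oxy]-2H-chromen-8-yl}-6-(3-methylbut-2-en-1-yl)-7-[(triisopropylsilyl)oxy]-3,4-dihydro-2H-chromene, via oxocarbenium ion 21 (not isolated)
Conditions: Et3SiH (5 equiv), BF3·OEt2 (2 equiv), CH2Cl2, −78 °C; Et3N quench at −78 °C
Reagents that add atoms: none
Why: Ionic hydrogenation of a lactol (Kraus-type reductive deoxygenation), in which BF3 ionises the anomeric hydroxyl to 21 and the excess silane should reduce it at −78 °C faster than it can lose the C3 proton, so that C3 keeps its configuration and the prenyl and chromene double bonds survive.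

Step 15
Reactants: 22 (3R)-3-{2,2-dimethyl-5-[(triisopropylsilyl)oxy]-2H-chromen-8-yl}-6-(3-methylbut-2-en-1-yl)-7-[(triisopropylsilyl)oxy]-3,4-dihydro-2H-chromene
Product: 23 8-[(3R)-7-hydroxy-6-(3-methylbut-2-en-1-yl)-3,4-dihydro-2H-chromen-3-yl]-2,2-dimethyl-2H-chromen-5-ol (target)
Conditions: Bu4NF (2.5 equiv), AcOH (2.5 equiv), THF, 0 °C
Reagents that add atoms: none
Why: Fluoride cleavage of the two aryl silyl ethers, buffered with acetic acid so that the ortho-prenyl phenol and the chromene see neither strong acid nor strong base.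

**Compound list**
1 | 2,4-dihydroxybenzaldehyde | O=Cc1ccc(O)cc1O | starting material
2 | 2-hydroxy-4-[(triisopropylsilyl)oxy]benzaldehyde | O=Cc1ccc(O[Si](C(C)C)(C(C)C)C(C)C)cc1O | intermediate
3 | 2-[(2-methylbut-3-yn-2-yl)oxy]-4-[(triisopropylsilyl)oxy]benzaldehyde | O=Cc1ccc(O[Si](C(C)C)(C(C)C)C(C)C)cc1OC(C)(C)C#C | intermediate
4 | 2-hydroxy-3-(3-methylbuta-1,2-dien-1-yl)-4-[(triisopropylsilyl)oxy]benzaldehyde (allenylphenol, not isolated) | O=Cc1ccc(O[Si](C(C)C)(C(C)C)C(C)C)c(C=C=C(C)C)c1O | intermediate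
5 | 5-(3-methylbut-2-en-1-ylidene)-6-oxo-4-[(triisopropylsilyl)oxy]cyclohexa-1,3-diene-1-carbaldehyde (dienone, not isolated) | O=CC1=CC=C(O[Si](C(C)C)(C(C)C)C(C)C)C(=CC=C(C)C)C1=O | intermediate
6 | 2,2-dimethyl-5-[(triisopropylsilyl)oxy]-2H-chromene-8-carbaldehyde | O=Cc1ccc(O[Si](C(C)C)(C(C)C)C(C)C)c2c1OC(C)(C)C=C2 | intermediate
7 | 8-(2-methoxyethenyl)-2,2-dimethyl-5-[(triisopropylsilyl)oxy]-2H-chromene (E/Z mixture) | COC=Cc1ccc(O[Si](C(C)C)(C(C)C)C(C)C)c2c1OC(C)(C)C=C2 | intermediate
8 | 2-{2,2-dimethyl-5-[(triisopropylsilyl)oxy]-2H-chromen-8-yl}acetaldehyde | O=CCc1ccc(O[Si](C(C)C)(C(C)C)C(C)C)c2c1OC(C)(C)C=C2 | intermediate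
9 | 2-{2,2-dimethyl-5-[(triisopropylsilyl)oxy]-2H-chromen-8-yl}acetic acid | OC(=O)Cc1ccc(O[Si](C(C)C)(C(C)C)C(C)C)c2c1OC(C)(C)C=C2 | intermediate
10 | 4-nitrophenyl 2-{2,2-dimethyl-5-[(triisopropylsilyl)oxy]-2H-chromen-8-yl}acetate | O=C(Cc1ccc(O[Si](C(C)C)(C(C)C)C(C)C)c2c1OC(C)(C)C=C2)Oc1ccc(cc1)[N+](=O)[O-] | intermediate
11 | 5-bromo-2,4-dihydroxybenzaldehyde | O=Cc1cc(Br)c(O)cc1O | starting material
12 | 5-bromo-2-hydroxy-4-[(triisopropylsilyl)oxy]benzaldehyde | O=Cc1cc(Br)c(O[Si](C(C)C)(C(C)C)C(C)C)cc1O | intermediate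
13 | 2-hydroxy-5-(3-methylbut-2-en-1-yl)-4-[(triisopropylsilyl)oxy]benzaldehyde | O=Cc1cc(CC=C(C)C)c(O[Si](C(C)C)(C(C)C)C(C)C)cc1O | intermediate
14 | 2-(hydroxymethyl)-4-(3-methylbut-2-en-1-yl)-5-[(triisopropylsilyl)oxy]phenol | OCc1cc(CC=C(C)C)c(O[Si](C(C)C)(C(C)C)C(C)C)cc1O | intermediate
15 | {2-hydroxy-5-(3-methylbut-2-en-1-yl)-4-[(triisopropylsilyl)oxy]phenyl}methylium (benzylic cation, not isolated) | [CH2+]c1cc(CC=C(C)C)c(O[Si](C(C)C)(C(C)C)C(C)C)cc1O | intermediate
16 | 4-(3-methylbut-2-en-1-yl)-2-[(4-methylbenzenesulfonyl)methyl]-5-[(triisopropylsilyl)oxy]phenol | Cc1ccc(cc1)S(=O)(=O)Cc1cc(CC=C(C)C)c(O[Si](C(C)C)(C(C)C)C(C)C)cc1O | intermediate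
17 | 6-methylidene-4-(3-methylbut-2-en-1-yl)-3-[(triisopropylsilyl)oxy]cyclohexa-2,4-dien-1-one (ortho-quinone methide, not isolated) | C=C1C=C(CC=C(C)C)C(O[Si](C(C)C)(C(C)C)C(C)C)=CC1=O | intermediate
18 | (Z)-2-{2,2-dimethyl-5-[(triisopropylsilyl)oxy]-2H-chromen-8-yl}-1-[(2R)-2-phenyl-2,3-dihydrobenzo[d]imidazo[2,1-b]thiazol-1-ium-1-yl]ethen-1-olate (ammonium enolate, not isolated) | [O-]/C(=C\c1ccc(O[Si](C(C)C)(C(C)C)C(C)C)c2c1OC(C)(C)C=C2)[N+]1=C2Sc3ccccc3N2C[C@H]1c1ccccc1 | intermediate
19 | (3R)-3-{2,2-dimethyl-5-[(triisopropylsilyl)oxy]-2H-chromen-8-yl}-6-(3-methylbut-2-en-1-yl)-7-[(triisopropylsilyl)oxy]-3,4-dihydro-2H-chromen-2-one | CC(C)=CCc1cc2c(cc1O[Si](C(C)C)(C(C)C)C(C)C)OC(=O)[C@@H](c1ccc(O[Si](C(C)C)(C(C)C)C(C)C)c3c1OC(C)(C)C=C3)C2 | intermediate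
20 | (3R)-3-{2,2-dimethyl-5-[(triisopropylsilyl)oxy]-2H-chromen-8-yl}-6-(3-methylbut-2-en-1-yl)-7-[(triisopropylsilyl)oxy]-3,4-dihydro-2H-chromen-2-ol (C2 epimers) | CC(C)=CCc1cc2c(cc1O[Si](C(C)C)(C(C)C)C(C)C)OC(O)[C@@H](c1ccc(O[Si](C(C)C)(C(C)C)C(C)C)c3c1OC(C)(C)C=C3)C2 | intermediate
21 | (3R)-3-{2,2-dimethyl-5-[(triisopropylsilyl)oxy]-2H-chromen-8-yl}-6-(3-methylbut-2-en-1-yl)-7-[(triisopropylsilyl)oxy]-3,4-dihydrochromenylium (oxocarbenium ion, not isolated) | CC(C)=CCc1cc2c(cc1O[Si](C(C)C)(C(C)C)C(C)C)[O+]=C[C@@H](c1ccc(O[Si](C(C)C)(C(C)C)C(C)C)c3c1OC(C)(C)C=C3)C2 | intermediate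
22 | (3R)-3-{2,2-dimethyl-5-[(triisopropylsilyl)oxy]-2H-chromen-8-yl}-6-(3-methylbut-2-en-1-yl)-7-[(triisopropylsilyl)oxy]-3,4-dihydro-2H-chromene | CC(C)=CCc1cc2c(cc1O[Si](C(C)C)(C(C)C)C(C)C)OC[C@@H](c1ccc(O[Si](C(C)C)(C(C)C)C(C)C)c3c1OC(C)(C)C=C3)C2 | intermediate
23 | 8-[(3R)-7-hydroxy-6-(3-methylbut-2-en-1-yl)-3,4-dihydro-2H-chromen-3-yl]-2,2-dimethyl-2H-chromen-5-ol | CC(C)=CCc1cc2c(cc1O)OC[C@@H](c1ccc(O)c3c1OC(C)(C)C=C3)C2 | target

**Totals**
Total step count: 15 (steps 1–7 for the ring B ester, steps 8–11 for the ring A sulfone, steps 12–15 after the union).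
Longest linear sequence: 11 steps (1–7, then 12–15).

**Steps most likely to fail**

Step 12. The annulation may suffer from erosion of enantiopurity (poor facial discrimination, or enolisation of the aryl lactone under the basic conditions). It may also suffer from loss of material through oligomerisation of the quinone methide or O-acylation of the phenoxide before it eliminates. The fallback sets out from acid 9 and aldehyde 13 and comes back to the route at target 23, using auxiliary-controlled alkylation and a Mitsunobu ring closure. Acid 9 is coupled with (R)-4-benzyloxazolidin-2-one (DCC, DMAP, CH2Cl2) to give the N-acyl oxazolidinone F1. Aldehyde 13 is silylated on the chelated hydroxyl (TIPSOTf, 2,6-lutidine) to the bis-silyl aldehyde F2, reduced (NaBH4) to the benzyl alcohol F3 and converted (CBr4, PPh3, 0 °C) into the benzyl bromide F4, which is used crude. The sodium enolate of F1 (NaN(SiMe3)2, THF, −78 °C) is alkylated with F4 on the face away from the benzyl group of the auxiliary to give the (2R) imide F5. LiBH4 (THF, trace water, 0 °C) releases the auxiliary and gives the primary alcohol F6. Bu4NF/AcOH removes the three silyl groups to give the tetraol F7. A Mitsunobu reaction (PPh3, DIAD, THF, 0 °C) closes ring C through the ortho phenol to give 23.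

Step 14. The oxocarbenium ion may lose the C3 proton to a 4H-chromene enol ether before hydride arrives (loss of configuration). Acid formed in the flask may also reduce or cyclise the chromene and prenyl alkenes. The fallback sets out from lactol 20 and comes back at 22 without any cationic intermediate. Lactol 20 is reduced further (NaBH4, THF–EtOH, 0 °C) to the phenol–alcohol diol F8. An intramolecular Mitsunobu etherification (PPh3, DIAD, THF, 0 °C) of the phenol on the primary carbinol then gives 22, the stereocentre not being involved.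

Step 9. Oxidative addition into the electron-rich, ortho-silyloxy C–Br bond may be slow. The prenyl group may be delivered through its tertiary terminus (reverse-prenyl isomer) or transferred to the aldehyde carbonyl. The fallback sets out from bromide 12 and comes back at 13 by building the prenyl group in two stages. Stille coupling of 12 with allyltributylstannane (Pd(PPh3)4, toluene, 100 °C), which has no terminus ambiguity and is standard on bromobenzaldehydes, gives the allyl arene F9. Cross-metathesis of F9 with 2-methyl-2-butene (as co-solvent, second-generation Grubbs catalyst, CH2Cl2, 40 °C) gives 13.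

**Further compounds**
F1 | step 12 | (4R)-4-benzyl-3-(2-{2,2-dimethyl-5-[(triisopropylsilyl)oxy]-2H-chromen-8-yl}acetyl)oxazolidin-2-one | O=C(Cc1ccc(O[Si](C(C)C)(C(C)C)C(C)C)c2c1OC(C)(C)C=C2)N1[C@H](Cc2ccccc2)COC1=O
F2 | step 12 | 5-(3-methylbut-2-en-1-yl)-2,4-bis[(triisopropylsilyl)oxy]benzaldehyde | O=Cc1cc(CC=C(C)C)c(O[Si](C(C)C)(C(C)C)C(C)C)cc1O[Si](C(C)C)(C(C)C)C(C)C
F3 | step 12 | {5-(3-methylbut-2-en-1-yl)-2,4-bis[(triisopropylsilyl)oxy]phenyl}methanol | OCc1cc(CC=C(C)C)c(O[Si](C(C)C)(C(C)C)C(C)C)cc1O[Si](C(C)C)(C(C)C)C(C)C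
F4 | step 12 | 1-(bromomethyl)-5-(3-methylbut-2-en-1-yl)-2,4-bis[(triisopropylsilyl)oxy]benzene | BrCc1cc(CC=C(C)C)c(O[Si](C(C)C)(C(C)C)C(C)C)cc1O[Si](C(C)C)(C(C)C)C(C)C
F5 | step 12 | (4R)-4-benzyl-3-[(2R)-2-{2,2-dimethyl-5-[(triisopropylsilyl)oxy]-2H-chromen-8-yl}-3-{5-(3-methylbut-2-en-1-yl)-2,4-bis[(triisopropylsilyl)oxy]phenyl}propanoyl]oxazolidin-2-one | O=C([C@H](Cc1cc(CC=C(C)C)c(O[Si](C(C)C)(C(C)C)C(C)C)cc1O[Si](C(C)C)(C(C)C)C(C)C)c1ccc(O[Si](C(C)C)(C(C)C)C(C)C)c2c1OC(C)(C)C=C2)N1[C@H](Cc2ccccc2)COC1=O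
F6 | step 12 | (2R)-2-{2,2-dimethyl-5-[(triisopropylsilyl)oxy]-2H-chromen-8-yl}-3-{5-(3-methylbut-2-en-1-yl)-2,4-bis[(triisopropylsilyl)oxy]phenyl}propan-1-ol | OC[C@@H](c1ccc(O[Si](C(C)C)(C(C)C)C(C)C)c2c1OC(C)(C)C=C2)Cc1cc(CC=C(C)C)c(O[Si](C(C)C)(C(C)C)C(C)C)cc1O[Si](C(C)C)(C(C)C)C(C)C
F7 | step 12 | 4-[(2R)-3-hydroxy-2-(5-hydroxy-2,2-dimethyl-2H-chromen-8-yl)propyl]-6-(3-methylbut-2-en-1-yl)benzene-1,3-diol | OC[C@@H](c1ccc(O)c2c1OC(C)(C)C=C2)Cc1cc(CC=C(C)C)c(O)cc1O
F8 | step 14 | 2-[(2R)-2-{2,2-dimethyl-5-[(triisopropylsilyl)oxy]-2H-chromen-8-yl}-3-hydroxypropyl]-4-(3-methylbut-2-en-1-yl)-5-[(triisopropylsilyl)oxy]phenol | OC[C@@H](c1ccc(O[Si](C(C)C)(C(C)C)C(C)C)c2c1OC(C)(C)C=C2)Cc1cc(CC=C(C)C)c(O[Si](C(C)C)(C(C)C)C(C)C)cc1O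
F9 | step 9 | 2-hydroxy-5-(prop-2-en-1-yl)-4-[(triisopropylsilyl)oxy]benzaldehyde | O=Cc1cc(CC=C)c(O[Si](C(C)C)(C(C)C)C(C)C)cc1O
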